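The constants of the steps are hidden, but the ratio of two of them can be read from the earlier runs and carried over to green and teal.

| setting | spring | noon | green | teal |
|---|---|---|---|---|
| free monomer | 0.056 M (fed, over 15 h) | 0.15 M (fed, over 15 h) | 0.25 M (fed, over 15 h) | 0.080 M (fed, over 15 h) |
| initiator | 25 mM | 25 mM | 25 mM | 25 mM |
| remark | run made earlier | run made earlier |  |  |
| time |  |  | 10 d | 10 d |

| run | time / d | monomer in chains / % |
|---|---|---|
| spring | 1.25 | 2.5 |
| spring | 2.50 | 6.8 |
| spring | 4.00 | 13.6 |
| spring | 5.00 | 20.2 |
| noon | 1.25 | 3.6 |
| noon | 2.50 | 11.3 |
| noon | 4.00 | 23.8 |
| noon | 5.00 | 32.1 |

(readings scatter by 0.5 percentage points)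

- the average divides the monomer in chains by the number of chains begun, living and dead together
- the numbers in the tables scatter with a standard deviation of 0.5 percentage points
- steps that have been proposed: free monomer + initiator -> living end + monomer in chains; free monomer + living end -> monomer in chains + living end; living end + free monomer -> dead end
- the earlier runs do not show the number of chains; that part of a forecast is a guess

- which of the two ends with the longer chains by the average number of monomer units in a chain (chains begun, living or dead) ("neither" if they lie within 10%) (green / teal / neither)
- average number of monomer units in a chain (chains begun, living or dead) at the end, green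
- average number of monomer units in a chain (chains begun, living or dead) at the end, teal

Free monomer begins a chain on meeting initiator and lengthens one on meeting a living end. The first spring reading, counted as chain starts, gives an uptake u = 0.0200 d⁻¹ of the free monomer, a rough reading. Let c be the initiator charge, and let s = (u/c) × time × mean free monomer, the time running from half the dosing time. The share of initiator used is then B = 1 − e^−s. If begun chains stay living, monomer in chains per c is B + ρ(s − B), and the length is 1 + ρ(s − B)/B. The noon run at 5.00 d, with s = 0.472, gives the reading ρ = 16.2. This ρ is how many times faster a living end takes free monomer than initiator does at equal concentration, a selectivity factor. The spring run, with s = 0.189, gives the reading 16.7.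

Turning the settings by hand, in this reckoning: at a fixed initiator charge and time, a larger charge of free monomer raises s, and the length rises with s. In this reckoning the initiator charge enters the length through s, by way of the mean free monomer. Dosing shifts the clock by 0.312 d, which is small beside 10 d. Averaging a trial s with the s that its monomer use returns, my own reckoning gives s = 1.15 and length 12.0 for green, and s = 0.458 and length 4.98 for teal.

The forecast reads the curves as “slow initiation followed by propagation from a growing living-end population” and names green, with 6.5 for green and 3.2 for teal, both below my lengths. Its constants for lengthening and for beginning, 9 and 0.9 per M per day, stand in a ratio of 10, smaller than ρ.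

The simulation names green, with 11.4 for green and 4.95 for teal.

    free monomer + initiator → living end + monomer in chains (k = 0.0320 M⁻¹ h⁻¹)
    free monomer + living end → monomer in chains + living end, rate k2*[living end]*[free monomer] (k = 0.550 M⁻¹ h⁻¹)
    living end + free monomer → dead end (k = 0.00690 M⁻¹ h⁻¹)

At 10.0 d green keeps 33% of its initiator charge and teal 64%. With s read from these, ρ gives 11.6 for green and 4.88 for teal. A neighbour of teal, charged with 0.015 M of initiator, keeps 61% of that charge at the same time, so s = 0.493 and ρ gives 5.28. The simulated neighbour ends at 5.42.

(The data were generated by integration with constants of no real substance, noise included.)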